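## Retrosynthetic overview

1. Glycerol ester last: the C15 carboxylic acid opens (S)-glycidyl acetate at the terminal epoxide carbon. The glycerol stereocentre is bought with (R)-glycidol.
2. C9–C11 bond: Negishi coupling of the ring-B enol triflate (C9–OTf, C8–CH3) with a five-carbon alkylzinc from (R)-methyl hydrogen 3-methylglutarate (C13 bought). The coupling fixes the tetrasubstituted C8=C9 alkene.
3. Ring A: one-flask [3+3] annulation of 6-methylcarvone with (Z)-3-bromo-1-iodopropene. C1–C10 forms by dienolate alkylation and C3–C4 by reductive Heck closure.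
4. Enabling feature: in (S)-carvone (ring B, bought with C5) the internal isopropenyl carbon (future C4, already carrying C19 as CH3 and C18 as =CH2) lies 1,3 to the enolisable α'-carbon (future C10) across the stereocentre C5. A C1–C2–C3 unit can therefore bridge them, and C10 is relayed from C5.
5. Ring order: ring B is bought, ring A is closed in the key step, then the side chain and the glycerol unit are attached.

Key step: step 4

Assumption: (S)-carvone, (R)-glycidol, ethyl (Z)-3-iodoacrylate and (R)-methyl hydrogen 3-methylglutarate are taken as purchasable in isomerically pure form; locants C1–C20 in the text are labdane numbering of the acid part.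

## Route

Step 1
Reactants: 1 (S)-(+)-carvone [(5S)-2-methyl-5-(prop-1-en-2-yl)cyclohex-2-en-1-one]
Product: 2 (5S,6RS)-2,6-dimethyl-5-(prop-1-en-2-yl)cyclohex-2-en-1-one (6-methylcarvone, C6 epimers, used as the mixture)
Conditions: LiN(iPr)2, THF, −78 °C; MeI, −78 to 0 °C
Reagents that add atoms: iodomethane, CI
Why: Kinetic α'-deprotonation of the enone and SN2 methylation of the lithium dienolate (enolate alkylation) should give the 6-methyl ketone, whose new C6 centre need not be controlled because it is planarised again in step 4.

Step 2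
Reactants: 3 ethyl (2Z)-3-iodoprop-2-enoate
Product: 4 (2Z)-3-iodoprop-2-en-1-ol
Conditions: iBu2AlH (2.2 equiv), CH2Cl2, −78 to 0 °C; aq. potassium sodium tartrate (KNaC4H4O6) work-up
Reagents that add atoms: none
Why: Hydride reduction of an α,β-unsaturated ester to the allylic alcohol (1,2-reduction) should leave the alkenyl iodide and its Z geometry untouched, and no stereocentre is formed.

Step 3
Reactants: 4 (2Z)-3-iodoprop-2-en-1-ol
Product: 5 (1Z)-3-bromo-1-iodoprop-1-ene
Conditions: CBr4, PPh3, CH2Cl2, 0 °C, dark; used directly
Reagents that add atoms: carbon tetrabromide, BrC(Br)(Br)Br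
Why: The Appel reaction converts the primary allylic alcohol into the bromide under neutral conditions without isomerising the Z-alkenyl iodide, and no stereocentre is formed.

Step 4
Reactants: 2 6-methylcarvone; 5 (1Z)-3-bromo-1-iodoprop-1-ene
Product: 7 (4aR,8aR)-2,5,5,8a-tetramethyl-4a,5,8,8a-tetrahydronaphthalen-1(4H)-one, via Z-iodoallyl ketone 6 (not isolated)
Conditions: LiN(iPr)2, THF, −78 °C; 5, DMPU, −78 to 0 °C; then, same flask, Pd(OAc)2 (5 mol%), PPh3 (10 mol%), HCO2Na, Bu4NCl, DMF, 70 °C
Reagents that add atoms: none
Why: LiN(iPr)2 removes the single α'-hydrogen of 2 and the cross-conjugated lithium dienolate is alkylated by the allylic bromide of 5 (SN2 enolate alkylation, as known for 6-alkylcarvones), which makes the C1–C10 bond and the quaternary centre C10 in 6. In the same flask zerovalent palladium inserts into the Z-alkenyl iodide, the alkenylpalladium adds syn across the isopropenyl group to make the C3–C4 bond, and the resulting neopentyl palladium species, which has no β-hydrogen, is reduced by formate (decarboxylation, then C–H reductive elimination) so that the former =CH2 becomes the second methyl on C4; the closest known reaction type is the reductive Heck cyclisation with hydride capture. Ring A is the only ring closed, by 6-exo-trig carbopalladation of a tether whose two arms sit trans-diequatorial on ring B, which gives the trans ring fusion. The one new stereocentre, C10, is set by substrate control from C5, because the electrophile should enter the dienolate face anti to the neighbouring isopropenyl group, leaving the C10 methyl trans to H-5; C4 is not stereogenic. The step needs α' over γ deprotonation (kinetic amide base at −78 °C), C- over O-alkylation and SN2 over SN2' (primary allylic bromide, lithium counter-ion), and 6-exo over 7-endo insertion ahead of premature hydride capture (ring size, alkene held close, sparingly soluble formate). The Z geometry of 5, without which the alkenylpalladium cannot reach C4, is carried through unchanged.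

Step 5
Reactants: 7 (4aR,8aR)-2,5,5,8a-tetramethyl-4a,5,8,8a-tetrahydronaphthalen-1(4H)-one
Product: 8 (2RS,4aR,8aR)-2,5,5,8a-tetramethyl-3,4,4a,5,6,7,8,8a-octahydronaphthalen-1(2H)-one (C2 epimers)
Conditions: H2 (1 atm), Pd/C, EtOAc, 20 °C
Reagents that add atoms: none
Why: Heterogeneous catalytic hydrogenation should saturate the cis-disubstituted ring-A alkene and the conjugated ring-B alkene while the hindered ketone stays, and the new C2 methyl centre may form as a mixture because it becomes sp2 again in step 6.

Step 6
Reactants: 8 (2RS,4aR,8aR)-2,5,5,8a-tetramethyl-3,4,4a,5,6,7,8,8a-octahydronaphthalen-1(2H)-one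
Product: 9 (4aR,8aR)-2,5,5,8a-tetramethyl-3,4,4a,5,6,7,8,8a-octahydronaphthalen-1-yl trifluoromethanesulfonate
Conditions: KN(SiMe3)2, THF, −78 to 0 °C; PhNTf2, 0 to 20 °C
Reagents that add atoms: N-phenylbis(trifluoromethanesulfonimide), O=S(=O)(N(c1ccccc1)S(=O)(=O)C(F)(F)F)C(F)(F)F
Why: Enolate O-sulfonylation (enol triflate formation) can only give the tetrasubstituted C1=C2 triflate because C2 carries the single α-hydrogen (C8a is quaternary), and no stereocentre is formed.

Step 7
Reactants: 10 (3R)-5-methoxy-3-methyl-5-oxopentanoic acid [(R)-methyl hydrogen 3-methylglutarate]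
Product: 11 methyl (3R)-5-hydroxy-3-methylpentanoate
Conditions: BH3·SMe2, THF, −10 to 20 °C; then H2O
Reagents that add atoms: none
Why: Chemoselective borane reduction of a carboxylic acid beside a methyl ester (via the acyloxyborane) should give the primary alcohol, and the C3 stereocentre bought with 10 is not touched.

Step 8
Reactants: 11 methyl (3R)-5-hydroxy-3-methylpentanoate
Product: 12 methyl (3S)-5-iodo-3-methylpentanoate
Conditions: I2, PPh3, imidazole, CH2Cl2, 0 to 20 °C
Reagents that add atoms: iodine, II
Why: Appel-type iodination of the primary alcohol should outrun lactonisation and does not touch the stereocentre, whose descriptor changes only by priority.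

Step 9
Reactants: 9 enol triflate; 12 methyl (3S)-5-iodo-3-methylpentanoate
Product: 14 methyl (3R)-3-methyl-5-[(4aR,8aR)-2,5,5,8a-tetramethyl-3,4,4a,5,6,7,8,8a-octahydronaphthalen-1-yl]pentanoate (methyl ent-labd-8-en-15-oate), via alkylzinc iodide 13 (not isolated)
Conditions: 12, Zn dust (activated with 5 mol% I2), DMA, 40 °C; then 9, Pd(OAc)2 (5 mol%), SPhos (10 mol%), THF, 50 °C
Reagents that add atoms: none
Why: In this Negishi coupling zinc insertion into the primary C–I bond gives an ester-tolerant alkylzinc, and a bulky electron-rich biarylphosphine–palladium catalyst should carry the hindered tetrasubstituted enol triflate through oxidative addition and fast reductive elimination, fixing the alkene at C8=C9 without forming a stereocentre.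

Step 10
Reactants: 14 methyl ent-labd-8-en-15-oate
Product: 15 (3R)-3-methyl-5-[(4aR,8aR)-2,5,5,8a-tetramethyl-3,4,4a,5,6,7,8,8a-octahydronaphthalen-1-yl]pentanoic acid (ent-labd-8-en-15-oic acid)
Conditions: LiOH, THF/MeOH/H2O, 40 °C; then 1 M HCl
Reagents that add atoms: lithium hydroxide, [Li+].[OH-]
Why: Ester saponification should proceed without risk, because the stereocentre is β to the carboxyl group and the tetrasubstituted alkene is inert to hydroxide.

Step 11
Reactants: 16 (R)-glycidol [(2R)-oxiran-2-ylmethanol]
Product: 17 (S)-glycidyl acetate [(2S)-oxiran-2-ylmethyl acetate]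
Conditions: Ac2O, NEt3, DMAP (cat.), CH2Cl2, 0 °C
Reagents that add atoms: acetic anhydride, CC(=O)OC(C)=O
Why: Acylation of the primary alcohol under nucleophilic catalysis leaves the epoxide and its stereocentre intact, the descriptor changing only by priority.

Step 12
Reactants: 15 ent-labd-8-en-15-oic acid; 17 (S)-glycidyl acetate
Product: 18 (2R)-3-acetoxy-2-hydroxypropyl (3R)-3-methyl-5-[(4aR,8aR)-2,5,5,8a-tetramethyl-3,4,4a,5,6,7,8,8a-octahydronaphthalen-1-yl]pentanoate (CNP0137802.3)
Conditions: Bu4NBr (10 mol%), toluene, 70 °C; chromatography on boric-acid-treated silica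
Reagents that add atoms: none
Why: Carboxylate ring opening of a terminal epoxide under quaternary ammonium halide catalysis (SN2 at the unsubstituted epoxide carbon) should give the 1,3-diacylglycerol with the free secondary hydroxyl, and the glycerol stereocentre is carried over from 16 because no bond to it is broken.

## Compound list

1 | (S)-(+)-carvone, (5S)-2-methyl-5-(prop-1-en-2-yl)cyclohex-2-en-1-one | CC1=CC[C@@H](CC1=O)C(C)=C | starting material
2 | (5S,6RS)-2,6-dimethyl-5-(prop-1-en-2-yl)cyclohex-2-en-1-one (6-methylcarvone) | O=C1C(C)=CC[C@H](C(C)=C)C1C | intermediate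
3 | ethyl (2Z)-3-iodoprop-2-enoate | CCOC(=O)/C=C\I | starting material
4 | (2Z)-3-iodoprop-2-en-1-ol | OC/C=C\I | intermediate
5 | (1Z)-3-bromo-1-iodoprop-1-ene | BrC/C=C\I | intermediate
6 | (5R,6R)-6-[(2Z)-3-iodoprop-2-en-1-yl]-2,6-dimethyl-5-(prop-1-en-2-yl)cyclohex-2-en-1-one | O=C1C(C)=CC[C@H](C(C)=C)[C@@]1(C)C/C=C\I | intermediate
7 | (4aR,8aR)-2,5,5,8a-tetramethyl-4a,5,8,8a-tetrahydronaphthalen-1(4H)-one (trans-fused) | O=C1C(C)=CC[C@@H]2C(C)(C)C=CC[C@@]12C | intermediate
8 | (2RS,4aR,8aR)-2,5,5,8a-tetramethyl-3,4,4a,5,6,7,8,8a-octahydronaphthalen-1(2H)-one | O=C1C(C)CC[C@@H]2C(C)(C)CCC[C@@]12C | intermediate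
9 | (4aR,8aR)-2,5,5,8a-tetramethyl-3,4,4a,5,6,7,8,8a-octahydronaphthalen-1-yl trifluoromethanesulfonate | O=S(=O)(OC1=C(C)CC[C@@H]2C(C)(C)CCC[C@@]12C)C(F)(F)F | intermediate
10 | (3R)-5-methoxy-3-methyl-5-oxopentanoic acid | COC(=O)C[C@H](C)CC(=O)O | starting material
11 | methyl (3R)-5-hydroxy-3-methylpentanoate | COC(=O)C[C@H](C)CCO | intermediate
12 | methyl (3S)-5-iodo-3-methylpentanoate | COC(=O)C[C@H](C)CCI | intermediate
13 | [(3S)-5-methoxy-3-methyl-5-oxopentyl]zinc iodide | COC(=O)C[C@H](C)CC[Zn]I | intermediate
14 | methyl (3R)-3-methyl-5-[(4aR,8aR)-2,5,5,8a-tetramethyl-3,4,4a,5,6,7,8,8a-octahydronaphthalen-1-yl]pentanoate | COC(=O)C[C@H](C)CCC1=C(C)CC[C@@H]2C(C)(C)CCC[C@@]12C | intermediate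
15 | (3R)-3-methyl-5-[(4aR,8aR)-2,5,5,8a-tetramethyl-3,4,4a,5,6,7,8,8a-octahydronaphthalen-1-yl]pentanoic acid | OC(=O)C[C@H](C)CCC1=C(C)CC[C@@H]2C(C)(C)CCC[C@@]12C | intermediate
16 | (R)-glycidol, (2R)-oxiran-2-ylmethanol | OC[C@@H]1CO1 | starting material
17 | (S)-glycidyl acetate, (2S)-oxiran-2-ylmethyl acetate | CC(=O)OC[C@@H]1CO1 | intermediate
18 | (2R)-3-acetoxy-2-hydroxypropyl (3R)-3-methyl-5-[(4aR,8aR)-2,5,5,8a-tetramethyl-3,4,4a,5,6,7,8,8a-octahydronaphthalen-1-yl]pentanoate | CC(=O)OC[C@@H](O)COC(=O)C[C@H](C)CCC1=C(C)CC[C@@H]2C(C)(C)CCC[C@@]12C | target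

## Step count and risks

Total step count: 12.
Longest linear sequence: 8 steps (steps 2, 3, 4, 5, 6, 9, 10, 12).

Steps most likely to fail:

1. Step 4. Formate may reduce the alkenyl–palladium bond before it has added across the isopropenyl group, or the alkylation may lose facial or C/O selectivity when it is not purified before the palladium stage. The fallback sets out from 2 and comes back at 7, and closes ring A by a cationic instead of a palladium route. The lithium dienolate of 2 is alkylated with (E)-(3-bromoprop-1-en-1-yl)trimethylsilane F1 (from commercial (E)-3-(trimethylsilyl)prop-2-en-1-ol and PBr3), and the alkenylsilane ketone F2 is isolated. CF3CO2H in CH2Cl2 at 0 °C should then protonate the isopropenyl group to the tertiary C4 cation. The alkenylsilane attacks through its silicon-bearing carbon (6-endo, β-silyl cation), and loss of the silyl group gives dienone 7 (vinylsilane-terminated cation–olefin cyclisation).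

2. Step 9. Oxidative addition at the tetrasubstituted, neopentyl-flanked triflate may be slower than protonolysis or homocoupling of the alkylzinc, so that the triflate is returned or reduced. The fallback sets out from 12 (with 9) and comes back at 14, and changes the nucleophile to a boron ate complex. Dehydroiodination of 12 with DBU in toluene at 80 °C gives methyl (3S)-3-methylpent-4-enoate F3. Hydroboration with 9-borabicyclo[3.3.1]nonane in THF gives methyl (3R)-5-(9-borabicyclo[3.3.1]nonan-9-yl)-3-methylpentanoate F4. B-alkyl Suzuki–Miyaura coupling of F4 with 9 (PdCl2(dppf), AsPh3, Cs2CO3, DMF/THF/H2O, 50 °C) gives 14.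

3. Step 12. At 70 °C the acetyl or the labdenoyl group may migrate to the secondary hydroxyl, or the carboxylate may attack the internal epoxide carbon, giving 1,2-diacyl isomers that are hard to separate. The fallback sets out from 15 and comes back at 18, and builds the glycerol unit by protection and enzymatic acylation instead of epoxide opening. Acid 15 is esterified with commercial (S)-solketal (EDC·HCl, DMAP, CH2Cl2) to give [(4R)-2,2-dimethyl-1,3-dioxolan-4-yl]methyl ester F5. The acetonide is removed with CF3CO2H/H2O in THF at 0 °C to give the (2R)-2,3-dihydroxypropyl ester F6. The primary hydroxyl of F6 is then acetylated selectively with vinyl acetate and Candida antarctica lipase B in tert-butyl methyl ether at 20 °C to give 18.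

## Further compounds

F1 | step 4 | (E)-(3-bromoprop-1-en-1-yl)trimethylsilane | C[Si](C)(C)/C=C/CBr
F2 | step 4 | (5R,6R)-2,6-dimethyl-5-(prop-1-en-2-yl)-6-[(2E)-3-(trimethylsilyl)prop-2-en-1-yl]cyclohex-2-en-1-one | O=C1C(C)=CC[C@H](C(C)=C)[C@@]1(C)C/C=C/[Si](C)(C)C
F3 | step 9 | methyl (3S)-3-methylpent-4-enoate | COC(=O)C[C@H](C)C=C
F4 | step 9 | methyl (3R)-5-(9-borabicyclo[3.3.1]nonan-9-yl)-3-methylpentanoate | COC(=O)C[C@H](C)CCB1C2CCCC1CCC2
F5 | step 12 | [(4R)-2,2-dimethyl-1,3-dioxolan-4-yl]methyl (3R)-3-methyl-5-[(4aR,8aR)-2,5,5,8a-tetramethyl-3,4,4a,5,6,7,8,8a-octahydronaphthalen-1-yl]pentanoate | O=C(C[C@H](C)CCC1=C(C)CC[C@@H]2C(C)(C)CCC[C@@]12C)OC[C@H]1COC(C)(C)O1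
F6 | step 12 | (2R)-2,3-dihydroxypropyl (3R)-3-methyl-5-[(4aR,8aR)-2,5,5,8a-tetramethyl-3,4,4a,5,6,7,8,8a-octahydronaphthalen-1-yl]pentanoate | O=C(C[C@H](C)CCC1=C(C)CC[C@@H]2C(C)(C)CCC[C@@]12C)OC[C@H](O)CO
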